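The elm run, with 0.040 M of substrate against 0.022 M of reagent, slows with time, and its readings leave open whether its reagent went into product or was also lost by itself.

- elm: substrate 0.040 M; reagent 0.022 M; run made earlier
- flask: substrate 0.020 M; reagent 0.0220 M; time 6.0 h

elm run (percent of the substrate charged)

| time / min | target / % | isomer of the product / % |
|---|---|---|
| 3.00 | 2.4 | 1.5 |
| 6.00 | 5.2 | 3.3 |
| 15.0 | 9.5 | 7.7 |
| 40.0 | 14.5 | 18.6 |

(each reading ± 0.5 percentage points)

- the reaction counts as stopped when no species that holds the substrate changes by six tenths of a point or more over the second half of the time

- which holds at 6.0 h: what has brought the reaction to rest, or that it has not come to rest (the reagent has run out first / all of the substrate has reacted / forward and back rates have come level / it is still moving)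
- how much target there is at 6.0 h, in percent of the substrate charged
- how much isomer of the product there is at 6.0 h, in percent of the substrate charged

I wrote S and R for the substrate and reagent concentrations and took the substrate's loss rate as kSR. The reading at 6.00 min gave a pseudo-first-order rate, k times the charged reagent, of 0.0148 min⁻¹.

I then solved two extreme versions. In the first, reagent goes one for one into product. That gives 31.9% conversion in elm at 40.0 min, against 33.1% read. In the flask it leaves 12.7% of the substrate at 6.0 h. The flask's reagent charge is larger than its substrate charge by a spare of 0.00200 M.

In the second, reagent falls by its own second-order loss at 2kR squared, with the same k and no draw by the product, which gives elm 32.3%, so the readings allow this version too. Adding the product's draw, each substrate consumed costs 1 + 2R/S of reagent. Integrated, this exhausts the reagent when the substrate stands at the stranded share, the substrate charge over the sum of both charges: 47.6% for the flask.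

This sum counts both draws, while each version matched elm with one, so I took it as the far end and expected the flask's substrate to stand between the first version's figure and the stranded share. At that far end, self-loss takes 0.0115 M, more than the spare. I therefore committed to reagent as the limiting reagent and a stop near the stranded share. With elm's target share as read at 40.0 min, 43.8%, that meant 23.0% target and 29.4% isomer of the product.

The forecast differed, saying it is still moving with 2.5% target and 85.5% isomer of the product, on the ground that “The total (target + isomer) fits 1:1 second-order S + R kinetics well”.

The flask gave this: the reagent has run out first, with 21.0% target and 35.5% isomer of the product.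

    2 reagent → self-condensation product (k = 0.0160 M⁻¹ s⁻¹)
    reagent + tight pair → target (k = 2.20 M⁻¹ s⁻¹)
    reagent + loose pair → isomer of the product (k = 29.0 M⁻¹ s⁻¹)
    tight pair ⇌ loose pair (K = 1.40, k = 0.0280 s⁻¹)
    substrate ⇌ tight pair (K = 0.00420, k = 0.00200 s⁻¹)

At 6.00 h the flask held 0% of its reagent and 43% of its substrate, against the stranded share of 47.6%, and its 0.00535 M of self-condensation product had taken 0.0107 M of reagent, more than the spare 0.00200 M. For the neighbour charged with 0.0088 M of reagent the stranded share is 69.4%, and that flask kept 65% of its substrate.

The data stem from a simulated flask with constants of no real substance.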